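**Retrosynthetic overview**
- The last step is a global O-demethylation of a tetradecamethyl ether. All six benzene rings are bought; none is built.
- Key disconnection: both biaryl C–C bonds (ring A–ring B and ring F–ring D) are cut at once. Rings B and D are made electrophilic as phenoxenium (aromatic enolonium) equivalents from a bis-phenol core and PhI(OAc)2; rings A and F come from a nucleophilic trimethoxyarene.
- The two free phenols on rings B and D are unmasked from acetyl groups by Baeyer–Villiger oxidation, after ring E has been put on the hindered central oxygen by Ullmann etherification.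
- The central phenol of ring C comes from an aldehyde by an earlier, chemoselective Baeyer–Villiger oxidation. That same aldehyde activates ring C for the double SNAr that joins rings B and D to it.
- Order of assembly: C + B + D, then C–OH, then + E, then B/D phenols, then + A + F, then deprotection.

Assumption: the target has no stereocentre and no stereogenic axis (each biaryl axis carries a symmetric 2,4,6-trihydroxyphenyl ring), so it is achiral and needs no stereocontrol.

**Step 1**
Reactants: 1 2,6-difluoro-4-methoxybenzaldehyde; 2 acetosyringone (2.3 equiv)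
Product: 3 2,6-bis(4-acetyl-2,6-dimethoxyphenoxy)-4-methoxybenzaldehyde
Conditions: Cs2CO3 (3 equiv), DMSO, 110 °C, Ar
Reagents that add atoms: none
Why: Double nucleophilic aromatic substitution (SNAr): the aldehyde activates both ortho C–F bonds and the phenoxide of 2 has only its oxygen as a nucleophilic site, so both fluorides are displaced; no stereocentre is formed.

**Step 2**
Reactants: 3 2,6-bis(4-acetyl-2,6-dimethoxyphenoxy)-4-methoxybenzaldehyde
Product: 5 2,6-bis(4-acetyl-2,6-dimethoxyphenoxy)-4-methoxyphenol, via aryl formate 4 (not isolated)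
Conditions: mCPBA (1.3 equiv), CH2Cl2, 0 °C → rt; aq NaHCO3 wash; then K2CO3 (cat.), MeOH, rt
Reagents that add atoms: mCPBA, OOC(=O)c1cccc(Cl)c1
Why: Baeyer–Villiger (Dakin-type) oxidation: the electron-rich, di-ortho-oxygenated aryl group of the aldehyde migrates far faster than the two aryl methyl ketones react without acid, and methanolysis of the formate frees the central phenol.

**Step 3**
Reactants: 5 2,6-bis(4-acetyl-2,6-dimethoxyphenoxy)-4-methoxyphenol; 6 5-iodo-1,2,3-trimethoxybenzene (1.5 equiv)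
Product: 7 1,3-bis(4-acetyl-2,6-dimethoxyphenoxy)-5-methoxy-2-(3,4,5-trimethoxyphenoxy)benzene
Conditions: CuI (20 mol %), picolinic acid (40 mol %), K3PO4 (2.5 equiv), DMSO, 100 °C, Ar
Reagents that add atoms: none
Why: Ullmann diaryl ether synthesis with the CuI/picolinic acid system developed for di-ortho-substituted phenols; 5 has a single free OH and the ketones are inert, so ring E goes only onto the central oxygen.

**Step 4**
Reactants: 7 1,3-bis(4-acetyl-2,6-dimethoxyphenoxy)-5-methoxy-2-(3,4,5-trimethoxyphenoxy)benzene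
Product: 9 1,3-bis(4-hydroxy-2,6-dimethoxyphenoxy)-5-methoxy-2-(3,4,5-trimethoxyphenoxy)benzene, via bis-acetate 8 (not isolated)
Conditions: mCPBA (3 equiv), TFA (0.5 equiv), CH2Cl2, rt, dark; aq Na2SO3/NaHCO3 wash; then K2CO3 (cat.), MeOH, rt, Ar
Reagents that add atoms: mCPBA, OOC(=O)c1cccc(Cl)c1
Why: Acid-catalysed Baeyer–Villiger oxidation of the two aryl methyl ketones, in which the para-aryloxy aryl group migrates in preference to methyl; methanolysis of the two aryl acetates then gives the bis-phenol.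

**Step 5**
Reactants: 9 1,3-bis(4-hydroxy-2,6-dimethoxyphenoxy)-5-methoxy-2-(3,4,5-trimethoxyphenoxy)benzene; 10 1,3,5-trimethoxybenzene (10 equiv)
Product: 11 1,3-bis[4-hydroxy-2,6-dimethoxy-3-(2,4,6-trimethoxyphenyl)phenoxy]-5-methoxy-2-(3,4,5-trimethoxyphenoxy)benzene
Conditions: PhI(OAc)2 (2.1 equiv, slow addition), HFIP, 3 Å MS, 0 °C, Ar
Reagents that add atoms: none
Why: Proposed new method: each 4-aryloxy-3,5-dimethoxyphenol unit exchanges onto trivalent iodine to give an aryloxy(phenyl)iodine acetate, a phenoxenium (aromatic enolonium) equivalent whose ortho carbon is electrophilic; in dry, non-nucleophilic HFIP the strongest nucleophile present, 10, attacks that ortho carbon (para is blocked by the aryloxy group and the two ortho sites are equivalent), PhI and AcOH leave and tautomerisation restores the phenol; one equivalent of oxidant per phenol and the greater crowding of the product OH hold the reaction at one arylation per ring; the closest known reaction types are the hypervalent-iodine-mediated oxidative phenol–arene cross-coupling and the acid-promoted arylation of quinone monoacetals; no stereogenic element is formed because the new aryl ring is symmetric about the axis.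

**Step 6**
Reactants: 11 1,3-bis[4-hydroxy-2,6-dimethoxy-3-(2,4,6-trimethoxyphenyl)phenoxy]-5-methoxy-2-(3,4,5-trimethoxyphenoxy)benzene
Product: 12 3,5-bis[2,4,6-trihydroxy-3-(2,4,6-trihydroxyphenyl)phenoxy]-4-(3,4,5-trihydroxyphenoxy)phenol (CNP0279880.0)
Conditions: BBr3 (30 equiv), CH2Cl2, −78 °C → rt, Ar; then degassed MeOH/H2O
Reagents that add atoms: none
Why: Lewis-acid ether cleavage with BBr3: bromide attacks each of the 14 O-methyl groups while the diaryl ether and biaryl bonds are untouched, and hydrolysis of the aryl borates gives the achiral hexadecaphenol.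

**Compound list**
1 | 2,6-difluoro-4-methoxybenzaldehyde | COc1cc(F)c(C=O)c(F)c1 | starting material
2 | acetosyringone, 1-(4-hydroxy-3,5-dimethoxyphenyl)ethan-1-one | CC(=O)c1cc(OC)c(O)c(OC)c1 | starting material
3 | 2,6-bis(4-acetyl-2,6-dimethoxyphenoxy)-4-methoxybenzaldehyde | COc1cc(Oc2c(OC)cc(C(C)=O)cc2OC)c(C=O)c(Oc2c(OC)cc(C(C)=O)cc2OC)c1 | intermediate
4 | 2,6-bis(4-acetyl-2,6-dimethoxyphenoxy)-4-methoxyphenyl formate | COc1cc(Oc2c(OC)cc(C(C)=O)cc2OC)c(OC=O)c(Oc2c(OC)cc(C(C)=O)cc2OC)c1 | intermediate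
5 | 2,6-bis(4-acetyl-2,6-dimethoxyphenoxy)-4-methoxyphenol | COc1cc(Oc2c(OC)cc(C(C)=O)cc2OC)c(O)c(Oc2c(OC)cc(C(C)=O)cc2OC)c1 | intermediate
6 | 5-iodo-1,2,3-trimethoxybenzene | COc1cc(I)cc(OC)c1OC | starting material
7 | 1,3-bis(4-acetyl-2,6-dimethoxyphenoxy)-5-methoxy-2-(3,4,5-trimethoxyphenoxy)benzene | COc1cc(Oc2c(OC)cc(C(C)=O)cc2OC)c(Oc2cc(OC)c(OC)c(OC)c2)c(Oc2c(OC)cc(C(C)=O)cc2OC)c1 | intermediate
8 | 1,3-bis(4-acetoxy-2,6-dimethoxyphenoxy)-5-methoxy-2-(3,4,5-trimethoxyphenoxy)benzene | COc1cc(Oc2c(OC)cc(OC(C)=O)cc2OC)c(Oc2cc(OC)c(OC)c(OC)c2)c(Oc2c(OC)cc(OC(C)=O)cc2OC)c1 | intermediate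
9 | 1,3-bis(4-hydroxy-2,6-dimethoxyphenoxy)-5-methoxy-2-(3,4,5-trimethoxyphenoxy)benzene | COc1cc(Oc2c(OC)cc(O)cc2OC)c(Oc2cc(OC)c(OC)c(OC)c2)c(Oc2c(OC)cc(O)cc2OC)c1 | intermediate
10 | 1,3,5-trimethoxybenzene | COc1cc(OC)cc(OC)c1 | starting material
11 | 1,3-bis[4-hydroxy-2,6-dimethoxy-3-(2,4,6-trimethoxyphenyl)phenoxy]-5-methoxy-2-(3,4,5-trimethoxyphenoxy)benzene | COc1cc(Oc2c(OC)cc(O)c(-c3c(OC)cc(OC)cc3OC)c2OC)c(Oc2cc(OC)c(OC)c(OC)c2)c(Oc2c(OC)cc(O)c(-c3c(OC)cc(OC)cc3OC)c2OC)c1 | intermediate
12 | 3,5-bis[2,4,6-trihydroxy-3-(2,4,6-trihydroxyphenyl)phenoxy]-4-(3,4,5-trihydroxyphenoxy)phenol (achiral) | Oc1cc(O)c(-c2c(O)cc(O)c(Oc3cc(O)cc(Oc4c(O)cc(O)c(-c5c(O)cc(O)cc5O)c4O)c3Oc3cc(O)c(O)c(O)c3)c2O)c(O)c1 | target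

**Totals**
Total step count: 6. Longest linear sequence: 6 steps (from 1 or 2 to 12).

**Steps most likely to fail**

Step 5 (twofold oxidative cross-coupling). Risks are loss of the para-aryloxy group from the phenoxenium ion, a second arylation on the same ring, and oxidation of 10. The fallback sets out from 9 and comes back at 11, and reverses the polarity on the other partner. 10 is plumbated with Pb(OAc)4 in CHCl3 at rt to give (2,4,6-trimethoxyphenyl)lead triacetate F1, an aryl cation equivalent of tetravalent lead. 9, F1 (2.1 equiv) and pyridine in CHCl3 at 40 °C then give 11 by Pinhey ortho-C-arylation (ligand coupling on lead). No free phenoxenium ion is formed, so the diaryl ether cannot be lost.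

Step 6 (cleavage of 14 methyl ethers to an air-sensitive polyphenol). Risks are incomplete demethylation and oxidation of the product on isolation. The fallback sets out from 11 and comes back at 12, and replaces direct isolation by capture and release. The crude BBr3 product is peracetylated at once (Ac2O, pyridine, DMAP, rt) to the hexadecaacetate of 12 F2, which is air-stable, can be purified on silica and can be separated from under-demethylated material. Acid methanolysis (HCl in degassed MeOH, 40 °C) then releases 12.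

Step 1 (double SNAr of a hindered, weakly nucleophilic phenoxide on a methoxy-deactivated fluoroaldehyde). The risk is that the second substitution stalls. The fallback sets out from 2 and comes back at 5, replacing steps 1 and 2. 2 (2 equiv) is added to 2,6-dichloro-1,4-benzoquinone (O=C1C=C(Cl)C(=O)C(Cl)=C1) with K2CO3 in MeCN at rt; addition–elimination on the far more electrophilic haloquinone gives 2,6-bis(4-acetyl-2,6-dimethoxyphenoxy)-1,4-benzoquinone F3. Na2S2O4 in THF/H2O reduces it to 2,6-bis(4-acetyl-2,6-dimethoxyphenoxy)benzene-1,4-diol F4. MeI (1.0 equiv) and K2CO3 in acetone then methylate the unhindered, more acidic 4-OH to give 5.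

**Further compounds**
F1 | step 5 | (2,4,6-trimethoxyphenyl)lead triacetate | COc1cc(OC)c([Pb](OC(C)=O)(OC(C)=O)OC(C)=O)c(OC)c1
F2 | step 6 | hexadecaacetate of 12 | CC(=O)Oc1cc(OC(C)=O)c(-c2c(OC(C)=O)cc(OC(C)=O)c(Oc3cc(OC(C)=O)cc(Oc4c(OC(C)=O)cc(OC(C)=O)c(-c5c(OC(C)=O)cc(OC(C)=O)cc5OC(C)=O)c4OC(C)=O)c3Oc3cc(OC(C)=O)c(OC(C)=O)c(OC(C)=O)c3)c2OC(C)=O)c(OC(C)=O)c1
F3 | step 1 | 2,6-bis(4-acetyl-2,6-dimethoxyphenoxy)-1,4-benzoquinone | O=C1C=C(Oc2c(OC)cc(C(C)=O)cc2OC)C(=O)C(Oc2c(OC)cc(C(C)=O)cc2OC)=C1
F4 | step 1 | 2,6-bis(4-acetyl-2,6-dimethoxyphenoxy)benzene-1,4-diol | Oc1cc(Oc2c(OC)cc(C(C)=O)cc2OC)c(O)c(Oc2c(OC)cc(C(C)=O)cc2OC)c1
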